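**Strategy.** Labels: seven-membered ring C1 (ester CH), C2, C3 (CMe), C7 (C–OH), C8, C9, C10 (CMe–OH); cyclopentane C3–C4–C5–C6 (iPr)–C7. The route cuts C7–C8 and C9–C10. The tertiary C7 oxygen lies 1,4 to C10 across the cycloheptane and C10 adjoins the oxygenated C1, so the C7 oxygen can be tied to C10 as a six-membered carbonyl ylide. The diazo dione precursor, a 2-(3-diazo-2-oxobutyl)cyclopentanone with cis C3 methyl and C6 isopropyl made from (S)-limonene, gives this ylide under rhodium catalysis. Trapping with ethynyl p-tolyl sulfone closes the seven-membered ring and sets the C7–O configuration in one operation. Unbridging at C10–O then leaves the C7 alcohol and a C1=C10 alkene for the trans-diol monoester.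

Key step: step 9

Remark (regiochemistry): in the cycloadduct the sulfonyl group is written on C8, because the alkyne β-carbon should bond to the nucleophilic ylide carbon C10; a C9 regioisomer would converge after desulfonylation.
Remark (C6 integrity): the ester is hydrolysed before the C7 ketone is unveiled and the γ-keto acid is activated as a mixed anhydride, so the epimerisable C6–H never meets hydroxide or HCl.
Remark (carbenoid): the C10 carbenoid carries β-hydrogens, so a bulky dirhodium carboxylate at low temperature is specified to hold back 1,2-hydride shift.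

Step 1
Reactants: 1 (S)-(−)-limonene
Product: 2 (4S)-1-methyl-4-(propan-2-yl)cyclohex-1-ene
Conditions: H2 (1 atm), RhCl(PPh3)3 (cat.), toluene, rt
Reagents that add atoms: none
Why: Homogeneous hydrogenation with RhCl(PPh3)3 should saturate the unhindered 1,1-disubstituted isopropenyl alkene much faster than the trisubstituted ring alkene, and the stereocentre is not touched.

Step 2
Reactants: 2 (4S)-1-methyl-4-(propan-2-yl)cyclohex-1-ene
Product: 4 (3S)-6-oxo-3-(propan-2-yl)heptanal, via secondary ozonide 3 (not isolated)
Conditions: O3, CH2Cl2, −78 °C; then Me2S, −78 °C → rt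
Reagents that add atoms: ozone, [O-][O+]=O
Why: Ozonolysis with reductive work-up cleaves the only alkene to the methyl ketone and the aldehyde, and the stereocentre is β to the aldehyde and cannot epimerise.

Step 3
Reactants: 4 (3S)-6-oxo-3-(propan-2-yl)heptanal
Product: 5 (5R)-2-methyl-5-(propan-2-yl)cyclopent-1-ene-1-carbaldehyde
Conditions: piperidine (cat.), AcOH (cat.), toluene, reflux (Dean–Stark)
Reagents that add atoms: none
Why: Amine-catalysed intramolecular aldol condensation, in which the aldehyde reacts through its enamine at the α-carbon with the methyl ketone to close the five-membered ring and dehydration gives the conjugated enal; the isopropyl-bearing centre is not acidified (its label changes from S to R by priority only).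

Step 4
Reactants: 5 (5R)-2-methyl-5-(propan-2-yl)cyclopent-1-ene-1-carbaldehyde
Product: 6 [(5R)-2-methyl-5-(propan-2-yl)cyclopent-1-en-1-yl]methanol
Conditions: NaBH4, CeCl3·7H2O, MeOH, 0 °C
Reagents that add atoms: none
Why: Luche 1,2-reduction should reduce the enal carbonyl without conjugate reduction.

Step 5
Reactants: 6 [(5R)-2-methyl-5-(propan-2-yl)cyclopent-1-en-1-yl]methanol, 7 triethyl orthoacetate
Product: 9 ethyl 2-[(1R,3R)-1-methyl-2-methylidene-3-(propan-2-yl)cyclopentyl]acetate, via mixed ketene acetal 8 (not isolated)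
Conditions: MeC(OEt)3 (excess), EtCO2H (cat.), 140 °C, EtOH distilled off
Reagents that add atoms: triethyl orthoacetate (7), CCOC(C)(OCC)OCC
Why: Johnson–Claisen rearrangement, in which acid-catalysed exchange gives ketene acetal 8 and its chair-like [3,3] shift forms the C3–C2 bond on the ring face opposite the neighbouring isopropyl group, so the new quaternary centre C3 should carry methyl cis to isopropyl; any minor C3 epimer is to be removed by chromatography here.

Step 6
Reactants: 9 ethyl 2-[(1R,3R)-1-methyl-2-methylidene-3-(propan-2-yl)cyclopentyl]acetate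
Product: 10 2-[(1R,3R)-1-methyl-2-methylidene-3-(propan-2-yl)cyclopentyl]acetic acid
Conditions: LiOH·H2O, THF/MeOH/H2O, 50 °C; then 1 M HCl
Reagents that add atoms: lithium hydroxide, [Li+].[OH-]
Why: Ester saponification is run while the future C7 carbonyl is still an alkene, so no base meets an enolisable C6–H.

Step 7
Reactants: 10 2-[(1R,3R)-1-methyl-2-methylidene-3-(propan-2-yl)cyclopentyl]acetic acid
Product: 12 2-[(1R,3R)-1-methyl-2-oxo-3-(propan-2-yl)cyclopentyl]acetic acid, via spiro ozonide 11 (not isolated)
Conditions: O3, CH2Cl2, −78 °C; then PPh3, −78 °C → rt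
Reagents that add atoms: ozone, [O-][O+]=O
Why: Ozonolysis of the exocyclic 1,1-disubstituted alkene with reductive work-up unveils the C7 ketone under neutral conditions that should not enolise C6.

Step 8
Reactants: 12 2-[(1R,3R)-1-methyl-2-oxo-3-(propan-2-yl)cyclopentyl]acetic acid
Product: 14 (2R,5R)-2-(3-diazo-2-oxobutyl)-2-methyl-5-(propan-2-yl)cyclopentan-1-one, via isobutyl carbonic mixed anhydride 13 (not isolated)
Conditions: i-BuOCOCl, N-methylmorpholine, THF, −20 °C; then CH3CHN2 (from N-ethyl-N-nitrosourea, KOH), Et2O, −20 → 0 °C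
Reagents that add atoms: diazoethane, CC=[N+]=[N-]
Why: Acylation of diazoethane by a mixed carbonic anhydride (diazoketone synthesis of the Arndt–Eistert type), in which the anhydride avoids the cyclic pseudo-chloride a γ-keto acid chloride can form, the diazoalkane attacks the more electrophilic carboxylic carbonyl of 13, and the departing isobutyl carbonate takes up the proton.

Step 9
Reactants: 14 (2R,5R)-2-(3-diazo-2-oxobutyl)-2-methyl-5-(propan-2-yl)cyclopentan-1-one, 15 ethynyl p-tolyl sulfone
Product: 18 C7–O–C10 oxygen-bridged vinyl sulfone cycloadduct (8-oxabicyclo[3.2.1]oct-6-en-2-one core: C1 ketone; C10 methyl; p-tolylsulfonyl on C8; C8=C9; cyclopentane fused at C3–C7; C3 methyl and C6 isopropyl on the face of the oxygen bridge), via rhodium carbenoid 16 (not isolated), via carbonyl ylide 17 (not isolated)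
Conditions: Rh2(O2CCPh3)4 (1 mol%), 15 (3 equiv), CH2Cl2, −40 → 0 °C, slow addition of 14
Reagents that add atoms: ethynyl p-tolyl sulfone (15), Cc1ccc(cc1)S(=O)(=O)C#C
Why: Rh2(O2CCPh3)4 extrudes N2 from 14 to give the electrophilic carbenoid 16 at C10, which the lone pair of the C7 ketone oxygen should capture through a six-membered array to release carbonyl ylide 17, and 17 then undergoes a concerted suprafacial (3+2) dipolar cycloaddition with 15. The closest known reaction type is the rhodium-catalysed cyclisation of 1-diazo-2,5-diones to six-membered carbonyl ylides followed by intermolecular trapping with acetylenic dipolarophiles. The oxygen-containing six-membered ring (C10–C1–C2–C3–C7–O) closes by attack of the carbonyl oxygen on the carbenoid carbon (O–C10 bond), and the seven-membered carbocycle, together with the dihydrofuran ring, closes by the cycloaddition that forms C7–C8 and C9–C10 across the ylide termini. C7 is set by the substrate: the C3 methyl is pseudo-axial on the ylide ring and the C6 isopropyl lies on the same face, so 15 should approach from the opposite face and leave the oxygen cis to both groups; C10 follows from C7 because the oxygen bridge can span only one face. The step needs chemoselectivity (ylide formation over 1,2-hydride shift from the C10 methyl, C–H insertion and proton loss from C6–H of the ylide), secured by the bulky carboxylate ligand, low temperature, slow addition of 14 and excess 15, and it needs facial selectivity, secured by the cis methyl/isopropyl pair. Regiochemistry is not critical because the sulfonyl group is removed in the next step.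

Step 10
Reactants: 18 oxygen-bridged vinyl sulfone cycloadduct
Product: 19 oxygen-bridged enone without sulfonyl group (C7–O–C10 bridge; C1 ketone; C8=C9)
Conditions: 6% Na/Hg, Na2HPO4, MeOH/THF, −20 °C
Reagents that add atoms: none
Why: Reductive desulfonylation of a vinyl sulfone with sodium amalgam (electron transfer, loss of sulfinate, protonation of the vinyl anion) should give the alkene, because the sp2 carbanion at C8 cannot expel the bridging alkoxide and the hindered ketone should not be reduced at this potential and temperature.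

Step 11
Reactants: 19 oxygen-bridged enone without sulfonyl group
Product: 20 saturated oxygen-bridged ketone (C7–O–C10 bridge; C1 ketone; C8 and C9 CH2)
Conditions: H2 (1 atm), 10% Pd/C, EtOAc, rt
Reagents that add atoms: none
Why: Heterogeneous hydrogenation of the strained cis-disubstituted bridge alkene creates no stereocentre and should leave the ketone and the ether bridge untouched.

Step 12
Reactants: 20 saturated oxygen-bridged ketone
Product: 23 (3R,3aS,8aR)-6,8a-dimethyl-3-(propan-2-yl)-2,3,4,5,8,8a-hexahydro-1H-azulen-3a-ol (C1=C10 alkene; free C7–OH), via hydrazone 21 (not isolated), via alkenyldiazene 22 (not isolated)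
Conditions: N2H4·H2O, KOH, diethylene glycol, 120 → 195 °C
Reagents that add atoms: none
Why: Kishner–Leonard eliminative reduction (the Wolff–Kishner counterpart of the Wharton reaction), in which the anion of hydrazone 21 expels the α-alkoxide at C10 to open the bridge to alkenyldiazene 22, which loses N2 and is protonated at C1, so the C1=C10 alkene and the C7 alcohol should arise regiospecifically with C3, C6 and C7 unchanged.

Step 13
Reactants: 23 (3R,3aS,8aR)-6,8a-dimethyl-3-(propan-2-yl)-2,3,4,5,8,8a-hexahydro-1H-azulen-3a-ol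
Product: 24 C1–C10 epoxide of 23 with the epoxide oxygen on the face of the C7 hydroxyl
Conditions: VO(acac)2 (cat.), t-BuOOH (decane), CH2Cl2, 0 °C → rt
Reagents that add atoms: tert-butyl hydroperoxide, CC(C)(C)OO
Why: Vanadium-catalysed hydroxyl-directed epoxidation, in which the vanadate ester of the C7 hydroxyl (1,4 to both alkene carbons) should deliver the peroxide oxygen across the ring, so C1 and C10 are set with the epoxide oxygen cis to C7–OH.

Step 14
Reactants: 24 C1–C10 epoxide with oxygen cis to C7–OH
Product: 25 (1R,3aR,5R,6R,8aS)-3a,6-dimethyl-1-(propan-2-yl)decahydroazulene-5,6,8a-triol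
Conditions: HClO4 (cat.), THF/H2O, 0 °C → rt
Reagents that add atoms: water, O
Why: Acid-catalysed epoxide hydrolysis of borderline SN2 character, in which water should attack the tertiary C10 anti to the protonated epoxide oxygen and invert it (C10–OH trans to C7–OH and to C1–OH) while the C1–O bond is retained; the C7 hydroxyl on the epoxide face cannot reach the rear of C10, so no transannular ether is expected.

Step 15
Reactants: 25 (1R,3aR,5R,6R,8aS)-3a,6-dimethyl-1-(propan-2-yl)decahydroazulene-5,6,8a-triol, 26 4-methoxybenzoyl chloride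
Product: 27 (1R,3aR,5R,6R,8aS)-6,8a-dihydroxy-3a,6-dimethyl-1-(propan-2-yl)decahydroazulen-5-yl 4-methoxybenzoate (CNP0244624.1)
Conditions: 26, pyridine, DMAP (cat.), CH2Cl2, 0 °C → rt
Reagents that add atoms: 4-methoxybenzoyl chloride (26), COc1ccc(cc1)C(Cl)=O
Why: DMAP-catalysed acylation should select the only secondary hydroxyl (C1) over the two tertiary hydroxyls at C7 and C10, with no stereocentre affected.

**Compound list**

1 | (S)-(−)-limonene | CC1=CC[C@H](CC1)C(C)=C | starting material
2 | (4S)-1-methyl-4-(propan-2-yl)cyclohex-1-ene | CC1=CC[C@H](CC1)C(C)C | intermediate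
3 | secondary ozonide of 2, 1-methyl-4-(propan-2-yl)-7,8,9-trioxabicyclo[4.2.1]nonane (isopropyl centre as in 2; formed in situ) | CC12CC[C@H](C(C)C)CC(OO1)O2 | intermediate
4 | (3S)-6-oxo-3-(propan-2-yl)heptanal | O=CC[C@H](CCC(C)=O)C(C)C | intermediate
5 | (5R)-2-methyl-5-(propan-2-yl)cyclopent-1-ene-1-carbaldehyde | O=CC1=C(C)CC[C@@H]1C(C)C | intermediate
6 | [(5R)-2-methyl-5-(propan-2-yl)cyclopent-1-en-1-yl]methanol | OCC1=C(C)CC[C@@H]1C(C)C | intermediate
7 | triethyl orthoacetate | CCOC(C)(OCC)OCC | starting material
8 | mixed ketene acetal, (5R)-1-{[(1-ethoxyethenyl)oxy]methyl}-2-methyl-5-(propan-2-yl)cyclopent-1-ene (formed in situ) | C=C(OCC)OCC1=C(C)CC[C@@H]1C(C)C | intermediate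
9 | ethyl 2-[(1R,3R)-1-methyl-2-methylidene-3-(propan-2-yl)cyclopentyl]acetate | CCOC(=O)C[C@@]1(C)CC[C@H](C(C)C)C1=C | intermediate
10 | 2-[(1R,3R)-1-methyl-2-methylidene-3-(propan-2-yl)cyclopentyl]acetic acid | OC(=O)C[C@@]1(C)CC[C@H](C(C)C)C1=C | intermediate
11 | spiro ozonide of 10, 2-[(6R,9R)-6-methyl-9-(propan-2-yl)-1,2,4-trioxaspiro[4.4]nonan-6-yl]acetic acid (spiro centre undefined; formed in situ) | OC(=O)C[C@@]1(C)CC[C@H](C(C)C)C12OCOO2 | intermediate
12 | 2-[(1R,3R)-1-methyl-2-oxo-3-(propan-2-yl)cyclopentyl]acetic acid | OC(=O)C[C@@]1(C)CC[C@H](C(C)C)C1=O | intermediate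
13 | isobutyl carbonic mixed anhydride of 12 (formed in situ) | CC(C)COC(=O)OC(=O)C[C@@]1(C)CC[C@H](C(C)C)C1=O | intermediate
14 | (2R,5R)-2-(3-diazo-2-oxobutyl)-2-methyl-5-(propan-2-yl)cyclopentan-1-one (methyl cis to isopropyl) | CC(=[N+]=[N-])C(=O)C[C@@]1(C)CC[C@H](C(C)C)C1=O | intermediate
15 | ethynyl p-tolyl sulfone | Cc1ccc(cc1)S(=O)(=O)C#C | starting material
16 | rhodium carbenoid at C10 derived from 14 (dirhodium tetracarboxylate core written as one Rh atom; formed in situ) | CC(=[Rh])C(=O)C[C@@]1(C)CC[C@H](C(C)C)C1=O | intermediate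
17 | six-membered carbonyl ylide C7=O(+)–C10(−) fused to the cyclopentane (formed in situ) | C[C-]1[O+]=C2[C@@H](C(C)C)CC[C@]2(C)CC1=O | intermediate
18 | C7–O–C10 oxygen-bridged vinyl sulfone cycloadduct: C1 ketone, C10 methyl, p-tolylsulfonyl on C8, C8=C9; C3 methyl, C6 isopropyl and oxygen bridge on one face | O=C1C[C@@]2(C)CC[C@H](C(C)C)[C@]23O[C@@]1(C)C=C3S(=O)(=O)c1ccc(C)cc1 | intermediate
19 | oxygen-bridged enone without sulfonyl group: C7–O–C10 bridge, C1 ketone, C8=C9 | O=C1C[C@@]2(C)CC[C@H](C(C)C)[C@]23O[C@@]1(C)C=C3 | intermediate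
20 | saturated oxygen-bridged ketone: C7–O–C10 bridge, C1 ketone (6,8a-dimethyl-3-(propan-2-yl)-3a,6-epoxy-perhydroazulen-7-one skeleton) | O=C1C[C@@]2(C)CC[C@H](C(C)C)[C@]23O[C@@]1(C)CC3 | intermediate
21 | hydrazone of 20 at C1 (formed in situ) | NN=C1C[C@@]2(C)CC[C@H](C(C)C)[C@]23O[C@@]1(C)CC3 | intermediate
22 | alkenyldiazene: C1(N=NH)=C10(CH3) with free C7–OH (formed in situ) | CC1=C(N=N)C[C@@]2(C)CC[C@H](C(C)C)[C@@]2(O)CC1 | intermediate
23 | (3R,3aS,8aR)-6,8a-dimethyl-3-(propan-2-yl)-2,3,4,5,8,8a-hexahydro-1H-azulen-3a-ol | CC1=CC[C@@]2(C)CC[C@H](C(C)C)[C@@]2(O)CC1 | intermediate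
24 | C1–C10 epoxide of 23, epoxide oxygen cis to C7–OH, C3 methyl and C6 isopropyl | C[C@@]12O[C@@H]1C[C@@]3(C)CC[C@H](C(C)C)[C@@]3(O)CC2 | intermediate
25 | (1R,3aR,5R,6R,8aS)-3a,6-dimethyl-1-(propan-2-yl)decahydroazulene-5,6,8a-triol | O[C@@H]1C[C@@]2(C)CC[C@H](C(C)C)[C@@]2(O)CC[C@@]1(C)O | intermediate
26 | 4-methoxybenzoyl chloride | COc1ccc(cc1)C(Cl)=O | starting material
27 | (1R,3aR,5R,6R,8aS)-6,8a-dihydroxy-3a,6-dimethyl-1-(propan-2-yl)decahydroazulen-5-yl 4-methoxybenzoate | COc1ccc(C(=O)O[C@@H]2C[C@@]3(C)CC[C@H](C(C)C)[C@@]3(O)CC[C@@]2(C)O)cc1 | target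

**Totals.** Total step count: 15. Longest linear sequence: 15 steps (1 to 27); 7, 15 and 26 enter as purchased reagents.

**Steps most likely to fail**

Step 9. The carbenoid may rearrange by 1,2-hydride shift from the C10 methyl or insert into a C–H bond before the hindered C7 oxygen captures it. The ylide may also lose the C6 proton before it meets the dipolarophile. The fallback sets out from 12, returns at 23, and closes the seven-membered ring by olefin metathesis instead of cycloaddition. Chemoselective reduction of the carboxylic acid with BH3·SMe2 (THF, 0 °C) should give (2R,5R)-2-(2-hydroxyethyl)-2-methyl-5-(propan-2-yl)cyclopentan-1-one F1. Dess–Martin oxidation gives 2-[(1R,3R)-1-methyl-2-oxo-3-(propan-2-yl)cyclopentyl]acetaldehyde F2. Wittig methylenation of the aldehyde alone (Ph3P=CH2, THF, −78 °C) gives (2R,5R)-2-methyl-5-(propan-2-yl)-2-(prop-2-en-1-yl)cyclopentan-1-one F3. Addition of 3-methylbut-3-en-1-ylmagnesium bromide with CeCl3 to the C7 carbonyl, from the face opposite the C3 methyl and C6 isopropyl, should give (1S,2R,5R)-2-methyl-1-(3-methylbut-3-en-1-yl)-5-(propan-2-yl)-2-(prop-2-en-1-yl)cyclopentan-1-ol F4. Ring-closing metathesis with the second-generation Grubbs catalyst RuCl2(PCy3)(H2IMes)(=CHPh) in CH2Cl2 at 40 °C then forms C1=C10 and delivers 23, from which steps 13 to 15 follow.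

Step 12. The hydrazone anion may be protonated at C1 and lose nitrogen with the ether bridge intact (ordinary Wolff–Kishner reduction). The hindered C1 carbonyl may also resist hydrazone formation. The fallback sets out from 20 and returns at 23. Dissolving-metal cleavage (Li, liquid NH3/THF, −78 °C) should break the C10–O bond α to the ketone and leave the regiodefined lithium C1(O)=C10 enolate. After removal of ammonia the enolate is trapped with PhNTf2 to give (3R,3aS,8aR)-3a-hydroxy-6,8a-dimethyl-3-(propan-2-yl)-1,2,3,3a,4,5,8,8a-octahydroazulen-7-yl trifluoromethanesulfonate F5. Palladium-catalysed formate reduction of the enol triflate (Pd(OAc)2, PPh3, Bu3N, HCO2H, DMF, 60 °C) then gives 23.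

Step 13. Oxygen delivery from the hindered tertiary C7 vanadate across the ring may be slow. Undirected epoxidation on the opposite face would then compete (poor facial selectivity), and an epoxide anti to C7–OH would be opened transannularly by that hydroxyl. The fallback sets out from 23 and returns at 27, without any substitution at the tertiary C10. Dihydroxylation with OsO4 (cat.) and N-methylmorpholine N-oxide in acetone/H2O is expected on the less hindered face, anti to the C3 methyl and C7 hydroxyl. It should give (1R,3aR,5S,6R,8aS)-3a,6-dimethyl-1-(propan-2-yl)decahydroazulene-5,6,8a-triol F6, the cis-diol with both new hydroxyls anti to C7–OH. A Mitsunobu reaction with 4-methoxybenzoic acid, PPh3 and diisopropyl azodicarboxylate in THF then inverts the secondary C1 carbinol and installs the ester in the same operation, giving 27.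

**Further compounds**

F1 | step 9 | (2R,5R)-2-(2-hydroxyethyl)-2-methyl-5-(propan-2-yl)cyclopentan-1-one | OCC[C@@]1(C)CC[C@H](C(C)C)C1=O
F2 | step 9 | 2-[(1R,3R)-1-methyl-2-oxo-3-(propan-2-yl)cyclopentyl]acetaldehyde | O=CC[C@@]1(C)CC[C@H](C(C)C)C1=O
F3 | step 9 | (2R,5R)-2-methyl-5-(propan-2-yl)-2-(prop-2-en-1-yl)cyclopentan-1-one | C=CC[C@@]1(C)CC[C@H](C(C)C)C1=O
F4 | step 9 | (1S,2R,5R)-2-methyl-1-(3-methylbut-3-en-1-yl)-5-(propan-2-yl)-2-(prop-2-en-1-yl)cyclopentan-1-ol | C=CC[C@@]1(C)CC[C@H](C(C)C)[C@@]1(O)CCC(C)=C
F5 | step 12 | (3R,3aS,8aR)-3a-hydroxy-6,8a-dimethyl-3-(propan-2-yl)-1,2,3,3a,4,5,8,8a-octahydroazulen-7-yl trifluoromethanesulfonate | CC1=C(OS(=O)(=O)C(F)(F)F)C[C@@]2(C)CC[C@H](C(C)C)[C@@]2(O)CC1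
F6 | step 13 | (1R,3aR,5S,6R,8aS)-3a,6-dimethyl-1-(propan-2-yl)decahydroazulene-5,6,8a-triol | O[C@H]1C[C@@]2(C)CC[C@H](C(C)C)[C@@]2(O)CC[C@@]1(C)O
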